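**Retrosynthetic overview**
- The target comes from a bicyclic keto-lactone by ketone reduction/acylation (C4 isobutyrate), allylic oxidation of an isopropenyl group to the 2-substituted acrolein, and desilylation.
- Key step: the keto-lactone forms from an acyclic aldehyde–keto-ester by a boron aldol cyclisation that closes the cyclohexane (C3a–C7a bond); the aldolate then lactonises in the same flask.
- The keto-ester comes from Negishi acylation of a chiral β-zinc ester with an acid chloride.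
- The acid comes from an Ireland–Claisen rearrangement that sets the quaternary methyl/vinyl carbon and the neighbouring isopropenyl carbon.
- The allylic alcohol for the Claisen ester comes from (R)-glyceraldehyde acetonide. Ring order: carbocycle and lactone form in one operation.

Assumption: the three starting materials in the compound list are taken as purchased; bicyclic compounds are numbered as 1-benzofuran-2-ones (O1, C2, C3, C3a, C4–C7, C7a). Stereochemical outcomes of steps 6, 9 and 10 are predictions from transition-state models, not verified results.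

**Step 1**
Reactants: 1 (R)-2,2-dimethyl-1,3-dioxolane-4-carbaldehyde
Product: 2 (S)-4-ethynyl-2,2-dimethyl-1,3-dioxolane
Conditions: dimethyl (1-diazo-2-oxopropyl)phosphonate, K2CO3, MeOH, 0 to 23 °C
Reagents that add atoms: dimethyl (1-diazo-2-oxopropyl)phosphonate, CC(=O)C(=[N+]=[N-])P(=O)(OC)OC
Why: Ohira–Bestmann (Seyferth–Gilbert) homologation converts the aldehyde into the terminal alkyne under mild base without touching the dioxolane stereocentre (R becomes S only by priority change).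

**Step 2**
Reactants: 2 (S)-4-ethynyl-2,2-dimethyl-1,3-dioxolane
Product: 4 (2E)-3-[(4S)-2,2-dimethyl-1,3-dioxolan-4-yl]but-2-en-1-ol, via alkenylalane 3 (not isolated)
Conditions: Al(CH3)3, Cp2ZrCl2 (0.25 equiv), CH2Cl2, −20 to 0 °C; then n-BuLi, (CH2O)n, THF, −78 to 23 °C
Reagents that add atoms: trimethylaluminium, C[Al](C)C; formaldehyde (from paraformaldehyde), C=O
Why: Negishi zirconium-catalysed syn-carboalumination puts CH3 on the internal and Al on the terminal alkyne carbon, and the alanate adds to formaldehyde with retention, fixing the E trisubstituted alkene.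

**Step 3**
Reactants: 4 (2E)-3-[(4S)-2,2-dimethyl-1,3-dioxolan-4-yl]but-2-en-1-ol, 5 3-methylbut-3-enoic acid
Product: 6 (2E)-3-[(4S)-2,2-dimethyl-1,3-dioxolan-4-yl]but-2-en-1-yl 3-methylbut-3-enoate
Conditions: DCC, DMAP (5 mol %), CH2Cl2, 0 °C
Reagents that add atoms: none
Why: Steglich esterification of the primary allylic alcohol, run cold with little DMAP so the β,γ-double bond of the acid stays out of conjugation.

**Step 4**
Reactants: 6 (2E)-3-[(4S)-2,2-dimethyl-1,3-dioxolan-4-yl]but-2-en-1-yl 3-methylbut-3-enoate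
Product: 7 (2E,4S)-4,5-dihydroxy-3-methylpent-2-en-1-yl 3-methylbut-3-enoate
Conditions: AcOH/H2O/THF (3:1:1), 40 °C
Reagents that add atoms: none
Why: acid-catalysed acetal hydrolysis frees the 1,2-diol and leaves the allylic ester intact, so the secondary oxygen can be carried as a non-chelating silyl ether.

**Step 5**
Reactants: 7 (2E,4S)-4,5-dihydroxy-3-methylpent-2-en-1-yl 3-methylbut-3-enoate
Product: 8 (2E,4S)-3-methyl-4,5-bis(triethylsilyloxy)pent-2-en-1-yl 3-methylbut-3-enoate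
Conditions: Et3SiCl (2.4 equiv), imidazole, DMF, 0 to 23 °C
Reagents that add atoms: chlorotriethylsilane, CC[Si](Cl)(CC)CC
Why: silyl ether formation on both hydroxyls; triethylsilyl is chosen because the primary ether can later be oxidised directly under Swern conditions.

**Step 6**
Reactants: 8 (2E,4S)-3-methyl-4,5-bis(triethylsilyloxy)pent-2-en-1-yl 3-methylbut-3-enoate
Product: 11 (2S,3S)-3-[(1S)-1,2-bis(triethylsilyloxy)ethyl]-3-methyl-2-(prop-1-en-2-yl)pent-4-enoic acid, via ketene silyl acetal 9 (not isolated), via trimethylsilyl ester 10 (not isolated)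
Conditions: LiN(iPr)2, THF, −78 °C; (CH3)3SiCl/Et3N, −78 to 23 °C; then 1 M HCl
Reagents that add atoms: none
Why: Ireland–Claisen rearrangement in which kinetic deprotonation in THF gives the E ketene silyl acetal, the chair transition state with the E allyl unit sets the quaternary/tertiary pair (2S,3S), and the new bond forms anti to the allylic C–OSiEt3 bond with the allylic H next to the alkene methyl (Felkin-type, minimal 1,2-allylic strain).

**Step 7**
Reactants: 11 (2S,3S)-3-[(1S)-1,2-bis(triethylsilyloxy)ethyl]-3-methyl-2-(prop-1-en-2-yl)pent-4-enoic acid, 12 methyl (S)-3-bromo-2-methylpropanoate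
Product: 15 methyl (2R,5S,6S,7S)-2,6-dimethyl-4-oxo-5-(prop-1-en-2-yl)-7,8-bis(triethylsilyloxy)-6-vinyloctanoate, via acid chloride 13 (not isolated), via organozinc bromide 14 (not isolated)
Conditions: 11, 1-chloro-N,N,2-trimethylprop-1-en-1-amine, CH2Cl2, 0 °C; 12, Zn, LiCl, THF, 40 °C; then Pd(PPh3)4 (5 mol %), THF, 0 to 23 °C
Reagents that add atoms: none
Why: Negishi acylation of the neutrally generated acid chloride with the configurationally stable β-zinc ester gives the γ-keto ester without epimerising the α-isopropenyl centre, the C2 methyl stereocentre coming unchanged from 12.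

**Step 8**
Reactants: 15 methyl (2R,5S,6S,7S)-2,6-dimethyl-4-oxo-5-(prop-1-en-2-yl)-7,8-bis(triethylsilyloxy)-6-vinyloctanoate
Product: 17 methyl (2R,5S,6S,7S)-2,6-dimethyl-4,8-dioxo-5-(prop-1-en-2-yl)-7-(triethylsilyloxy)-6-vinyloctanoate, via alkoxysulfonium chloride 16 (not isolated)
Conditions: (COCl)2, DMSO, CH2Cl2, −78 to −40 °C; then Et3N, −78 to 0 °C
Reagents that add atoms: none
Why: Swern oxidation in which the activated sulfoxide cleaves the primary triethylsilyl ether selectively and oxidises it in place to the aldehyde, the hindered secondary silyl ether staying on.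

**Step 9 (key step)**
Reactants: 17 methyl (2R,5S,6S,7S)-2,6-dimethyl-4,8-dioxo-5-(prop-1-en-2-yl)-7-(triethylsilyloxy)-6-vinyloctanoate
Product: 21 (3R,3aR,5S,6S,7S,7aS)-3,6-dimethyl-5-(prop-1-en-2-yl)-7-(triethylsilyloxy)-6-vinyl-3,3a,5,6,7,7a-hexahydro-1-benzofuran-2,4-dione, via boron enolate 18 (not isolated), via boron aldolate 19 (not isolated), via hydroxy keto ester 20 (not isolated)
Conditions: n-Bu2BOTf, iPr2NEt, CH2Cl2, −78 to −20 °C; then pH 7 buffer, H2O2, MeOH, 0 °C; then PPTS, CH2Cl2, 23 °C (one flask)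
Reagents that add atoms: none
Why: soft enolisation on the unhindered CH2 side gives the Z boron enolate, whose intramolecular (6-enolendo) Zimmerman–Traxler aldol closes the cyclohexanone with the isopropenyl group equatorial and the C–OSiEt3 bond anti to the aldehyde C=O, so the new C7a oxygen is trans to OSiEt3 and cis to the C3a side chain, and this cis γ-hydroxy ester lactonises at once, giving carbocycle and lactone in one operation.

**Step 10**
Reactants: 21 (3R,3aR,5S,6S,7S,7aS)-3,6-dimethyl-5-(prop-1-en-2-yl)-7-(triethylsilyloxy)-6-vinyl-3,3a,5,6,7,7a-hexahydro-1-benzofuran-2,4-dione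
Product: 23 (3R,3aS,4S,5S,6S,7S,7aS)-3,6-dimethyl-2-oxo-5-(prop-1-en-2-yl)-7-(triethylsilyloxy)-6-vinyloctahydro-1-benzofuran-4-yl 2-methylpropanoate, via lithium alkoxide 22 (not isolated)
Conditions: LiBH(s-Bu)3, THF, −78 °C; then (CH3)2CHCOCl, DMAP (cat.), −78 to 0 °C
Reagents that add atoms: 2-methylpropanoyl chloride, CC(C)C(Cl)=O
Why: diastereoselective ketone reduction in which the bulky hydride enters anti to the axial C6 methyl and C7a–O bond (equatorial attack) to give the all-cis C4 alkoxide, which is acylated cold before it can translactonise.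

**Step 11**
Reactants: 23 (3R,3aS,4S,5S,6S,7S,7aS)-3,6-dimethyl-2-oxo-5-(prop-1-en-2-yl)-7-(triethylsilyloxy)-6-vinyloctahydro-1-benzofuran-4-yl 2-methylpropanoate
Product: 25 (3R,3aS,4S,5R,6S,7S,7aS)-3,6-dimethyl-2-oxo-5-(3-oxoprop-1-en-2-yl)-7-(triethylsilyloxy)-6-vinyloctahydro-1-benzofuran-4-yl 2-methylpropanoate, via allylic alcohol 24 (not isolated)
Conditions: SeO2 (30 mol %), t-BuOOH, CH2Cl2, 23 °C; then MnO2, CH2Cl2, 23 °C
Reagents that add atoms: selenium dioxide, O=[Se]=O; tert-butyl hydroperoxide, CC(C)(C)OO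
Why: SeO2 allylic oxidation (ene reaction then 2,3-sigmatropic shift) attacks the methyl of the 1,1-disubstituted alkene, the vinyl group having no allylic hydrogen, and MnO2 takes the remaining allylic alcohol to the enal.

**Step 12**
Reactants: 25 (3R,3aS,4S,5R,6S,7S,7aS)-3,6-dimethyl-2-oxo-5-(3-oxoprop-1-en-2-yl)-7-(triethylsilyloxy)-6-vinyloctahydro-1-benzofuran-4-yl 2-methylpropanoate
Product: 26 (3R,3aS,4S,5R,6S,7S,7aS)-7-hydroxy-3,6-dimethyl-2-oxo-5-(3-oxoprop-1-en-2-yl)-6-vinyloctahydro-1-benzofuran-4-yl 2-methylpropanoate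
Conditions: HF·pyridine, pyridine, THF, 0 to 23 °C
Reagents that add atoms: none
Why: fluoride desilylation of the secondary triethylsilyl ether under buffered conditions that leave the enal, the isobutyrate and the lactone intact.

**Compound list**
1 | (R)-2,2-dimethyl-1,3-dioxolane-4-carbaldehyde | O=C[C@H]1COC(C)(C)O1 | starting material
2 | (S)-4-ethynyl-2,2-dimethyl-1,3-dioxolane | C#C[C@H]1COC(C)(C)O1 | intermediate
3 | [(1E)-2-[(4S)-2,2-dimethyl-1,3-dioxolan-4-yl]prop-1-en-1-yl]dimethylalane | C[Al](C)/C=C(\C)[C@H]1COC(C)(C)O1 | intermediate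
4 | (2E)-3-[(4S)-2,2-dimethyl-1,3-dioxolan-4-yl]but-2-en-1-ol | OC/C=C(\C)[C@H]1COC(C)(C)O1 | intermediate
5 | 3-methylbut-3-enoic acid | C=C(C)CC(=O)O | starting material
6 | (2E)-3-[(4S)-2,2-dimethyl-1,3-dioxolan-4-yl]but-2-en-1-yl 3-methylbut-3-enoate | C=C(C)CC(=O)OC/C=C(\C)[C@H]1COC(C)(C)O1 | intermediate
7 | (2E,4S)-4,5-dihydroxy-3-methylpent-2-en-1-yl 3-methylbut-3-enoate | C=C(C)CC(=O)OC/C=C(\C)[C@H](O)CO | intermediate
8 | (2E,4S)-3-methyl-4,5-bis(triethylsilyloxy)pent-2-en-1-yl 3-methylbut-3-enoate | C=C(C)CC(=O)OC/C=C(\C)[C@H](O[Si](CC)(CC)CC)CO[Si](CC)(CC)CC | intermediate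
9 | (1E)-3-methyl-1-(trimethylsilyloxy)buta-1,3-dien-1-yl (2E,4S)-3-methyl-4,5-bis(triethylsilyloxy)pent-2-en-1-yl ether (E ketene silyl acetal of 8) | C=C(C)/C=C(/O[Si](C)(C)C)OC/C=C(\C)[C@H](O[Si](CC)(CC)CC)CO[Si](CC)(CC)CC | intermediate
10 | trimethylsilyl (2S,3S)-3-[(1S)-1,2-bis(triethylsilyloxy)ethyl]-3-methyl-2-(prop-1-en-2-yl)pent-4-enoate | C=C[C@](C)([C@H](O[Si](CC)(CC)CC)CO[Si](CC)(CC)CC)[C@H](C(C)=C)C(=O)O[Si](C)(C)C | intermediate
11 | (2S,3S)-3-[(1S)-1,2-bis(triethylsilyloxy)ethyl]-3-methyl-2-(prop-1-en-2-yl)pent-4-enoic acid | C=C[C@](C)([C@H](O[Si](CC)(CC)CC)CO[Si](CC)(CC)CC)[C@H](C(C)=C)C(=O)O | intermediate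
12 | methyl (S)-3-bromo-2-methylpropanoate | BrC[C@@H](C)C(=O)OC | starting material
13 | (2S,3S)-3-[(1S)-1,2-bis(triethylsilyloxy)ethyl]-3-methyl-2-(prop-1-en-2-yl)pent-4-enoyl chloride | C=C[C@](C)([C@H](O[Si](CC)(CC)CC)CO[Si](CC)(CC)CC)[C@H](C(C)=C)C(Cl)=O | intermediate
14 | bromo[(2S)-3-methoxy-2-methyl-3-oxopropyl]zinc | Br[Zn]C[C@@H](C)C(=O)OC | intermediate
15 | methyl (2R,5S,6S,7S)-2,6-dimethyl-4-oxo-5-(prop-1-en-2-yl)-7,8-bis(triethylsilyloxy)-6-vinyloctanoate | C=C[C@](C)([C@H](O[Si](CC)(CC)CC)CO[Si](CC)(CC)CC)[C@H](C(C)=C)C(=O)C[C@@H](C)C(=O)OC | intermediate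
16 | alkoxydimethylsulfonium chloride of 15 at C8 (C8–O–S+(CH3)2 in place of C8–OSiEt3) | C=C[C@](C)([C@H](O[Si](CC)(CC)CC)CO[S+](C)C)[C@H](C(C)=C)C(=O)C[C@@H](C)C(=O)OC.[Cl-] | intermediate
17 | methyl (2R,5S,6S,7S)-2,6-dimethyl-4,8-dioxo-5-(prop-1-en-2-yl)-7-(triethylsilyloxy)-6-vinyloctanoate | C=C[C@](C)([C@H](O[Si](CC)(CC)CC)C=O)[C@H](C(C)=C)C(=O)C[C@@H](C)C(=O)OC | intermediate
18 | Z di-n-butylboron enolate of 17 (C4–O–B(n-Bu)2, C3=C4) | C=C[C@](C)([C@H](O[Si](CC)(CC)CC)C=O)[C@H](C(C)=C)/C(OB(CCCC)CCCC)=C/[C@@H](C)C(=O)OC | intermediate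
19 | methyl (2R)-2-[(1R,2S,3S,4S,5S)-2-(dibutylboryloxy)-4-methyl-6-oxo-5-(prop-1-en-2-yl)-3-(triethylsilyloxy)-4-vinylcyclohexyl]propanoate | C=C[C@]1(C)[C@H](O[Si](CC)(CC)CC)[C@@H](OB(CCCC)CCCC)[C@@H]([C@@H](C)C(=O)OC)C(=O)[C@H]1C(C)=C | intermediate
20 | methyl (2R)-2-[(1R,2S,3S,4S,5S)-2-hydroxy-4-methyl-6-oxo-5-(prop-1-en-2-yl)-3-(triethylsilyloxy)-4-vinylcyclohexyl]propanoate | C=C[C@]1(C)[C@H](O[Si](CC)(CC)CC)[C@@H](O)[C@@H]([C@@H](C)C(=O)OC)C(=O)[C@H]1C(C)=C | intermediate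
21 | (3R,3aR,5S,6S,7S,7aS)-3,6-dimethyl-5-(prop-1-en-2-yl)-7-(triethylsilyloxy)-6-vinyl-3,3a,5,6,7,7a-hexahydro-1-benzofuran-2,4-dione | C=C[C@]1(C)[C@H](O[Si](CC)(CC)CC)[C@H]2OC(=O)[C@H](C)[C@H]2C(=O)[C@H]1C(C)=C | intermediate
22 | lithium (3R,3aS,4S,5S,6S,7S,7aS)-3,6-dimethyl-2-oxo-5-(prop-1-en-2-yl)-7-(triethylsilyloxy)-6-vinyloctahydro-1-benzofuran-4-olate | C=C[C@]1(C)[C@H](O[Si](CC)(CC)CC)[C@H]2OC(=O)[C@H](C)[C@H]2[C@@H](O[Li])[C@H]1C(C)=C | intermediate
23 | (3R,3aS,4S,5S,6S,7S,7aS)-3,6-dimethyl-2-oxo-5-(prop-1-en-2-yl)-7-(triethylsilyloxy)-6-vinyloctahydro-1-benzofuran-4-yl 2-methylpropanoate | C=C[C@]1(C)[C@H](O[Si](CC)(CC)CC)[C@H]2OC(=O)[C@H](C)[C@H]2[C@@H](OC(=O)C(C)C)[C@H]1C(C)=C | intermediate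
24 | (3R,3aS,4S,5S,6S,7S,7aS)-5-(3-hydroxyprop-1-en-2-yl)-3,6-dimethyl-2-oxo-7-(triethylsilyloxy)-6-vinyloctahydro-1-benzofuran-4-yl 2-methylpropanoate | C=C[C@]1(C)[C@H](O[Si](CC)(CC)CC)[C@H]2OC(=O)[C@H](C)[C@H]2[C@@H](OC(=O)C(C)C)[C@H]1C(=C)CO | intermediate
25 | (3R,3aS,4S,5R,6S,7S,7aS)-3,6-dimethyl-2-oxo-5-(3-oxoprop-1-en-2-yl)-7-(triethylsilyloxy)-6-vinyloctahydro-1-benzofuran-4-yl 2-methylpropanoate | C=C[C@]1(C)[C@H](O[Si](CC)(CC)CC)[C@H]2OC(=O)[C@H](C)[C@H]2[C@@H](OC(=O)C(C)C)[C@H]1C(=C)C=O | intermediate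
26 | (3R,3aS,4S,5R,6S,7S,7aS)-7-hydroxy-3,6-dimethyl-2-oxo-5-(3-oxoprop-1-en-2-yl)-6-vinyloctahydro-1-benzofuran-4-yl 2-methylpropanoate (CNP0198892.2) | C=C[C@]1(C)[C@H](O)[C@H]2OC(=O)[C@H](C)[C@H]2[C@@H](OC(=O)C(C)C)[C@H]1C(=C)C=O | target

**Totals**
Total step count: 12. Longest linear sequence: 12 steps (1 to 26); 5 and 12 enter as purchased partners.

**Three steps most likely to fail**

Step 9 (aldol cyclisation/lactonisation). Risks are enolisation of the α-silyloxy aldehyde instead of the ketone and the wrong facial sense relative to the resident centres; the competing chair is estimated to lie only slightly higher. Fallback: setting out from 17, pyrrolidine/AcOH (toluene, 50 °C) gives by aldol condensation the cyclohexenone methyl (2R)-2-[(3R,4S,5S)-4-methyl-6-oxo-5-(prop-1-en-2-yl)-3-(triethylsilyloxy)-4-vinylcyclohex-1-en-1-yl]propanoate F1. LiOH (THF/H2O, 0 °C) then gives (2R)-2-[(3R,4S,5S)-4-methyl-6-oxo-5-(prop-1-en-2-yl)-3-(triethylsilyloxy)-4-vinylcyclohex-1-en-1-yl]propanoic acid F2. DBU (MeCN, 23 °C) closes the lactone by reversible 5-exo oxa-Michael addition and protonation, so the C7a oxygen (trans to OSiEt3), the cis ring fusion and the convex C3 methyl are set under thermodynamic control, and the route is rejoined at 21.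

Step 6 (Ireland–Claisen). Risks are the geometry of the dienolate from the β,γ-unsaturated ester and only moderate facial control by the allylic silyloxy centre.

Step 11 (SeO2 oxidation). Risks are low conversion, over-oxidation and attack at the ring methine. Fallback: setting out from 23, Ca(OCl)2/CO2 (CH2Cl2/H2O, 0 °C) gives by ene-type chlorination the allylic chloride (3R,3aS,4S,5R,6S,7S,7aS)-5-(3-chloroprop-1-en-2-yl)-3,6-dimethyl-2-oxo-7-(triethylsilyloxy)-6-vinyloctahydro-1-benzofuran-4-yl 2-methylpropanoate F3. 4-Methylmorpholine N-oxide (MeCN, 23 °C, Kornblum-type oxidation) converts it into the enal, rejoining the route at 25.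

**Further compounds**
F1 | step 9 | methyl (2R)-2-[(3R,4S,5S)-4-methyl-6-oxo-5-(prop-1-en-2-yl)-3-(triethylsilyloxy)-4-vinylcyclohex-1-en-1-yl]propanoate | C=C[C@]1(C)[C@H](O[Si](CC)(CC)CC)C=C([C@@H](C)C(=O)OC)C(=O)[C@H]1C(C)=C
F2 | step 9 | (2R)-2-[(3R,4S,5S)-4-methyl-6-oxo-5-(prop-1-en-2-yl)-3-(triethylsilyloxy)-4-vinylcyclohex-1-en-1-yl]propanoic acid | C=C[C@]1(C)[C@H](O[Si](CC)(CC)CC)C=C([C@@H](C)C(=O)O)C(=O)[C@H]1C(C)=C
F3 | step 11 | (3R,3aS,4S,5R,6S,7S,7aS)-5-(3-chloroprop-1-en-2-yl)-3,6-dimethyl-2-oxo-7-(triethylsilyloxy)-6-vinyloctahydro-1-benzofuran-4-yl 2-methylpropanoate | C=C[C@]1(C)[C@H](O[Si](CC)(CC)CC)[C@H]2OC(=O)[C@H](C)[C@H]2[C@@H](OC(=O)C(C)C)[C@H]1C(=C)CCl
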